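## Structural features

The target is an isoflavone: a benzo ring (ring A) fused to a 4-pyranone (ring C), with a 2,4,5-trimethoxyphenyl group (ring B) joined through the C3–C1' bond. Ring A is substituted on every carbon: OH at C5 and C8 (para, a hydroquinone), OMe at C7, a 3-methylbut-2-enyl (prenyl) chain at C6, and the ring fusion at C4a/C8a. There is no stereocentre, and the prenyl alkene carries two identical methyl groups, so no stereochemical element has to be controlled. Three functions are fragile. The 5,8-hydroquinone is oxidised to the quinone by air or any oxidant. The prenyl group is closed onto the neighbouring 5-OH by acid and is attacked by electrophilic halogen. C2 of the pyranone is opened by hydroxide, alkoxide or secondary amines. The real difficulty is ring A: three oxygen functions must be told apart and a carbon chain placed on the last free carbon, while ring B, whose C2' and C5' methoxy groups are also para, is as oxidisable as ring A and rules out an unselective oxidative demethylation late in the route. The key step uses ring B: its oxygens at C2' and C5' are para, those at C4' and C5' are adjacent, and C1' (bearing the chromone) is next to C2'. This is the 4-alkoxyphenol pattern that a chromium carbene benzannulation builds around a terminal alkyne on C3.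

## Logic of the disconnections

**20 from 18 (through 19).** The O8–CH3 bond is the last to be changed. This keeps the hydroquinone masked as a stable monomethyl ether until the final flask. It uses the one difference between rings A and B at that stage: only ring A has a free OH para to a methoxy group. The forward step must oxidise through the phenol only, sparing the para-dimethoxy pair of ring B and the prenyl alkene, and must reduce 19 before its electron-poor pyranone is attacked.

**18 from 16 and 17.** The C6–CH2 bond is cut, leaving a C6 bromide in 16. C6 is the only carbon of ring A without oxygen, so a halide there turns the prenylation into a cross-coupling with no choice of ring position. The acid- and halogen-sensitive side chain is thereby kept out of all earlier steps. The forward step needs oxidative addition at a bromide flanked by OH and OMe, and transfer of the allyl unit at its CH2 end.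

**16 from 15, and 15 from 14.** Two O–CH3 bonds are adjusted: the C5 ether is restored (16 to 15) and the C2' ether removed (15 to 14). 14 is what ring construction delivers, with the carbonyl-derived oxygen necessarily free. The C5 ether is the only one peri to the C4 carbonyl. Forward, a Lewis acid must cleave one methyl ether out of six, and the methylation must not open ring C.

**14 from 7 and 12 (key disconnection).** Ring B is taken apart by cutting C5'–C6', C1'–C2' and C2'–C3'. The tetrasubstituted arene shrinks to an ethynyl group on C3 of 7 and to the alkoxyvinyl carbene plus one CO ligand of 12. Every ring B substituent is then placed by construction, and the chromone, the C8 oxygen and the C6 bromide travel as spectators. The forward step demands a single orientation of alkyne insertion and tolerance of the enone and the aryl bromide.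

**12 from 8 and 9.** The bond between the carbene carbon and the vinyl carbon, and the carbene O–CH3 bond, are cut, returning 8 and 9. The forward sequence needs α-metalation of 8 (to 10), addition to a CO ligand (to 11) and O-alkylation without acid, since the enol ether tolerates neither acid nor long storage.

**7 from 6, and 6 from 4 and 5.** The C–Si bond and then the C3–C(sp) bond are cut. An iodide on C3 is the standard electrophile for carbon attachment there, and the silyl cap of 5 prevents double coupling. Forward, palladium must choose C3–I over C6–Br, and the silyl group must leave without a nucleophile adding to C2.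

**4 from 2 (through 3).** O1–C2, C3–I and C2–C3 are cut, reducing ring C to the acetyl group and ortho phenol of 2 plus a one-carbon reagent. The forward step needs the phenol to close on the iminium carbon of the iodinated form of 3. Ring A has no free position at this point, so iodine has nowhere else to go.

**2 from 1.** The C–Br bond at the future C6 is cut. In 1 this is the only unsubstituted ring carbon and ring B does not yet exist, so a halogenation that would be a selectivity problem late is unambiguous early. The forward step must brominate the ring and not the acetyl methyl group.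

## Other disconnections considered

**Alternative 1:** The cut is the C4a–C5 bond, so that ring A is assembled from a four-membered ring and the enol ether double bond of a dihydropyran. In the forward key step, heating the cyclobutenone A2 would open the four-membered ring to a ketene. A 6π closure onto the dihydropyran alkene and tautomerisation would then give the racemic chromane-5,8-diol A1 with a silyl ether at C4.

- In its favour: all four ring A substituents (C5–OH, C6 prenyl, C7–OMe, C8–OH) are fixed by the substituents of A2. No aromatic halogenation, cross-coupling or late oxidation of ring A is needed, and the step is thermal and metal-free. On ring A this is the better plan, since the chosen route spends steps 1, 8, 9 and 10 on what this closure does at once.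
- Against it here: A1 is a chromane at the wrong oxidation level and has no ring B. C4 must be desilylated and oxidised, C2–C3 dehydrogenated, and C3 halogenated and arylated, all on a hydroquinone that must first be protected and finally released. The prenyl group would have to survive the C3 halogenation. Making A2 also requires a nucleophile to distinguish the two carbonyls of an unsymmetrical cyclobutenedione.
- Comparison: structurally it solves the hard ring and leaves the easy one, while the chosen plan does the reverse and handles ring A by conventional aromatic chemistry. Mechanistically both rest on a 6π closure of a ketene, and the alternative is the equal or better, having no regiochemical variable and no stoichiometric metal. On step economy it is expected to be longer than ten steps once the redox and protecting-group moves after A1 are counted. The racemic C4 centre of A1 is of no consequence because it is oxidised later.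

**Alternative 2:** The cut is C2–C3, with C2 taken from an O-methyl carbon of a symmetric 2,4,6-trimethoxyphenyl ketone. In the forward key step, Rh2(OAc)4 (divalent rhodium) would decompose the diazo ketone A4. The carbene at C3 would insert into a C–H bond of an ortho methoxy group and close ring C as the racemic isoflavanone A3.

- In its favour: A4 is a diazo-transfer product of a deoxybenzoin, and the two ortho methoxy groups are equivalent. The metal is catalytic, which is better than the stoichiometric chromium of the chosen plan. Ring B is brought in with its oxygens in place.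
- Against it here: a six-membered insertion is not the preferred ring size for such carbenes. The ether oxygen can attack the carbene first and lead, after a shift, to a benzofuranone. The two electron-rich arenes and the silyl isopropyl C–H bonds are further competing sites, which is why the C2' oxygen must be silylated instead of methylated, at the cost of a later exchange. A3 must then be dehydrogenated. Ring A arrives with C6 and C8 unsubstituted, so the C8 oxygenation para to a chelated phenol and the C6 prenylation would both fall after ring B is present.
- Comparison: structurally it is the equal of the chosen plan for rings B and C but leaves ring A least prepared. Mechanistically it needs chemoselectivity among several carbene pathways, where the chosen step needs regioselectivity in one alkyne insertion. The step count to the isoflavone is similar, with more steps after it.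

**Alternative 3:** The cuts are C3–C4 and O1–C2. In the forward key step, heating the benzodioxinone A6 with the enamine A7 would release the ketal carbonyl component and generate an ortho-quinoid ketene. The enamine β-carbon would add to the ketene carbon, the phenolic oxygen would close on the iminium carbon, and loss of the amine would give the isoflavone A5.

- In its favour: it is the most convergent of the four plans. Ring B arrives with all three methoxy groups, the 5-OH is free without a Lewis acid step, and no metal is used. On step count to an isoflavone core it is the better plan.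
- Against it here: A5 has hydrogen at both C6 and C8. The C8 hydroxylation para to a hydrogen-bonded phenol and a C6-selective prenylation would then have to be done with ring B present. Building the C8 oxygen and a C6 handle into A6 would require a hexasubstituted salicylate, whose synthesis erodes the step advantage. The ketene forms only at high temperature, where an enamine of an electron-rich arylacetaldehyde can self-condense and the liberated amine can trap the ketene.
- Comparison: structurally it is the equal of the chosen plan for rings B and C and weaker for ring A. Mechanistically it is a two-bond polar annulation, against a three-bond organometallic one, and is simpler to run. It is shorter to the core, but probably not to the target.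

Key step: step 6

Assumption: 1 (2'-hydroxy-3',4',6'-trimethoxyacetophenone) is taken as purchasable; its C3' methoxy group is the future C8 oxygen, so no oxygen has to be introduced on ring A later.

## Route

Step 1
Reactants: 1 1-(2-hydroxy-3,4,6-trimethoxyphenyl)ethanone
Product: 2 1-(3-bromo-6-hydroxy-2,4,5-trimethoxyphenyl)ethanone
Conditions: NBS (1.05 equiv), MeCN, 0 °C → rt
Reagents that add atoms: N-bromosuccinimide, O=C1CCC(=O)N1Br
Why: Electrophilic aromatic bromination at the only unsubstituted ring carbon, which is para to the phenol and flanked by two methoxy groups; under polar, non-radical conditions the ring reacts far faster than the acetyl methyl group.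

Step 2
Reactants: 2 1-(3-bromo-6-hydroxy-2,4,5-trimethoxyphenyl)ethanone
Product: 4 6-bromo-3-iodo-5,7,8-trimethoxy-4H-chromen-4-one, via enaminone 3 (not isolated)
Conditions: DMF-DMA, 95 °C; evaporate; I2 (2 equiv), CHCl3, rt; aq. Na2S2O3 wash
Reagents that add atoms: N,N-dimethylformamide dimethyl acetal, COC(OC)N(C)C; iodine, II
Why: Condensation of the acetyl methyl group with the formamide acetal gives the push–pull enaminone; iodine attacks its α-carbon and the ortho phenol closes on the iminium carbon with loss of dimethylamine (iodocyclisation of 2-hydroxyaryl enaminones), and the fully substituted ring A offers iodine no other site.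

Step 3
Reactants: 4 6-bromo-3-iodo-5,7,8-trimethoxy-4H-chromen-4-one; 5 ethynyltrimethylsilane
Product: 6 6-bromo-5,7,8-trimethoxy-3-[(trimethylsilyl)ethynyl]-4H-chromen-4-one
Conditions: PdCl2(PPh3)2 (3 mol %), CuI (5 mol %), Et3N, THF, rt
Reagents that add atoms: none
Why: Sonogashira coupling; oxidative addition into the C3–I bond of the iodoenone is much faster at rt than into the electron-rich C6–Br bond between two methoxy groups, and the tertiary amine does not open the pyranone.

Step 4
Reactants: 6 6-bromo-5,7,8-trimethoxy-3-[(trimethylsilyl)ethynyl]-4H-chromen-4-one
Product: 7 6-bromo-3-ethynyl-5,7,8-trimethoxy-4H-chromen-4-one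
Conditions: TBAF (1.1 equiv), AcOH (1.2 equiv), THF, 0 °C
Reagents that add atoms: none
Why: Fluoride-induced protodesilylation of the alkynylsilane; the acetic acid buffer keeps the medium from becoming basic enough for conjugate attack at C2.

Step 5
Reactants: 8 methyl vinyl ether; 9 Cr(CO)6
Product: 12 pentacarbonyl[methoxy(1-methoxyethenyl)carbene]chromium (CO)5Cr=C(OMe)C(OMe)=CH2, via 1-methoxyvinyllithium 10 (not isolated), via Li[(CO)5CrC(O)C(OMe)=CH2] 11 (not isolated)
Conditions: t-BuLi, THF, −78 → 0 °C; Cr(CO)6, THF, 0 °C → rt; evaporate; Me3OBF4, CH2Cl2, 0 °C
Reagents that add atoms: trimethyloxonium tetrafluoroborate, C[O+](C)C.F[B-](F)(F)F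
Why: Fischer carbene synthesis: α-lithiation of the enol ether, addition of the vinyllithium to a carbonyl ligand of the hexacarbonyl and O-methylation of the acylate; anhydrous alkylation spares the enol ether, and 12 is used soon after filtration through silica.

Step 6
Reactants: 7 6-bromo-3-ethynyl-5,7,8-trimethoxy-4H-chromen-4-one; 12 pentacarbonyl[methoxy(1-methoxyethenyl)carbene]chromium
Product: 14 6-bromo-3-(2-hydroxy-4,5-dimethoxyphenyl)-5,7,8-trimethoxy-4H-chromen-4-one, via tricarbonylchromium arene complex 13 (not isolated)
Conditions: 12 (1.5 equiv), degassed THF (0.05 M), 55 °C, Ar; then air, CH2Cl2, daylight, rt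
Reagents that add atoms: none
Why: Thermal loss of one CO from 12 frees a site on zerovalent chromium, and 7 inserts into the Cr=C bond so that its CH terminus bonds to the carbene carbon (C5'–C6'). Insertion of a CO ligand into the resulting vinylcarbene gives a chromium-bound dienylketene and forms C1'–C2'. Ring B then closes by a thermally allowed 6π electrocyclisation of this ketene onto the CH2 terminus of the methoxyvinyl group (C2'–C3'), and tautomerisation of the cyclohexadienone gives the phenol, held as its Cr(CO)3 complex 13. The closest known reaction type is the Dötz benzannulation of alkenyl(alkoxy)carbene complexes, including α-alkoxyalkenyl ones, with terminal aryl- and alkenylacetylenes. No stereocentre is formed. The selectivity needed is the orientation of alkyne insertion: the bulky chromonyl substituent stays away from the carbene carbon and ends next to the CO-derived carbon, which places C1' beside C2'–OH and the unsubstituted alkyne carbon at C6'. The alkyne sits on the α-carbon of the enone and is not a conjugated ynone, the C2=C3 bond and the C6–Br bond are not substrates for the carbene at this temperature, and THF with high dilution favours the phenol over cyclobutenone or two-alkyne products. Air releases 14 from 13 without oxidising the new 4-methoxyphenol, which a cerium-based work-up would convert to a quinone.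

Step 7
Reactants: 14 6-bromo-3-(2-hydroxy-4,5-dimethoxyphenyl)-5,7,8-trimethoxy-4H-chromen-4-one
Product: 15 6-bromo-5,7,8-trimethoxy-3-(2,4,5-trimethoxyphenyl)-4H-chromen-4-one
Conditions: MeI (3 equiv), K2CO3 (2 equiv), acetone, 40 °C
Reagents that add atoms: iodomethane, CI
Why: Williamson methylation of the only free phenol; carbonate in acetone is mild enough to leave the pyranone closed.

Step 8
Reactants: 15 6-bromo-5,7,8-trimethoxy-3-(2,4,5-trimethoxyphenyl)-4H-chromen-4-one
Product: 16 6-bromo-5-hydroxy-7,8-dimethoxy-3-(2,4,5-trimethoxyphenyl)-4H-chromen-4-one
Conditions: BCl3 (1.5 equiv), CH2Cl2, −78 → 0 °C; then H2O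
Reagents that add atoms: none
Why: Chelation-controlled demethylation: boron binds the C4 carbonyl and the peri 5-methoxy oxygen in a six-membered chelate and chloride removes that methyl group, the selectivity known for converting polymethoxylated flavones into 5-hydroxy derivatives; the other five methyl ethers lack this assistance at low temperature.

Step 9
Reactants: 16 6-bromo-5-hydroxy-7,8-dimethoxy-3-(2,4,5-trimethoxyphenyl)-4H-chromen-4-one; 17 tributyl(3-methylbut-2-en-1-yl)stannane
Product: 18 5-hydroxy-7,8-dimethoxy-6-(3-methylbut-2-en-1-yl)-3-(2,4,5-trimethoxyphenyl)-4H-chromen-4-one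
Conditions: 17 (1.5 equiv), Pd[P(t-Bu)3]2 (5 mol %), CsF (2.2 equiv), dioxane, 90 °C
Reagents that add atoms: none
Why: Stille coupling with a zerovalent palladium catalyst built for hindered aryl bromides and activated by fluoride; reductive elimination at the less substituted allyl terminus, reinforced by the two ortho substituents, should give the linear prenyl group.

Step 10
Reactants: 18 5-hydroxy-7,8-dimethoxy-6-(3-methylbut-2-en-1-yl)-3-(2,4,5-trimethoxyphenyl)-4H-chromen-4-one
Product: 20 5,8-dihydroxy-7-methoxy-6-(3-methylbut-2-en-1-yl)-3-(2,4,5-trimethoxyphenyl)-4H-chromen-4-one, via chromene-4,5,8-trione 19 (not isolated)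
Conditions: PhI(OAc)2 (1.1 equiv), MeCN–H2O (3:1), 0 °C; then aq. Na2S2O4, rt, Ar
Reagents that add atoms: water, O
Why: Oxidative demethylation of a 4-methoxyphenol: the 5-OH exchanges onto iodine, water adds at C8 para to it and methanol is lost to give the quinone, which dithionite reduces in the same flask; the oxidant needs a free phenol, so the para-dimethoxy pair of ring B and the prenyl alkene should be spared.

## Compound list

1 | 1-(2-hydroxy-3,4,6-trimethoxyphenyl)ethanone (2'-hydroxy-3',4',6'-trimethoxyacetophenone) | CC(=O)c1c(O)c(OC)c(OC)cc1OC | starting material
2 | 1-(3-bromo-6-hydroxy-2,4,5-trimethoxyphenyl)ethanone | CC(=O)c1c(O)c(OC)c(OC)c(Br)c1OC | intermediate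
3 | (E)-1-(3-bromo-6-hydroxy-2,4,5-trimethoxyphenyl)-3-(dimethylamino)prop-2-en-1-one | CN(C)/C=C/C(=O)c1c(O)c(OC)c(OC)c(Br)c1OC | intermediate (not isolated)
4 | 6-bromo-3-iodo-5,7,8-trimethoxy-4H-chromen-4-one | COc1c(Br)c(OC)c(OC)c2occ(I)c(=O)c12 | intermediate
5 | ethynyltrimethylsilane | C#C[Si](C)(C)C | starting material
6 | 6-bromo-5,7,8-trimethoxy-3-[(trimethylsilyl)ethynyl]-4H-chromen-4-one | COc1c(Br)c(OC)c(OC)c2occ(C#C[Si](C)(C)C)c(=O)c12 | intermediate
7 | 6-bromo-3-ethynyl-5,7,8-trimethoxy-4H-chromen-4-one | COc1c(Br)c(OC)c(OC)c2occ(C#C)c(=O)c12 | intermediate
8 | methyl vinyl ether | C=COC | starting material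
9 | Cr(CO)6 | O=C=[Cr](=C=O)(=C=O)(=C=O)(=C=O)=C=O | starting material
10 | 1-methoxyvinyllithium | [Li]C(=C)OC | intermediate (not isolated)
11 | Li[(CO)5CrC(O)C(OMe)=CH2], lithium pentacarbonyl(2-methoxy-1-oxidoprop-2-en-1-ylidene)chromate | [Li+].COC(=C)C([O-])=[Cr](=C=O)(=C=O)(=C=O)(=C=O)=C=O | intermediate (not isolated)
12 | (CO)5Cr=C(OMe)C(OMe)=CH2, pentacarbonyl[methoxy(1-methoxyethenyl)carbene]chromium | COC(=C)C(OC)=[Cr](=C=O)(=C=O)(=C=O)(=C=O)=C=O | intermediate
13 | Cr(CO)3 complex of 14, bound η6 to ring B | COc1c(Br)c(OC)c(OC)c2occ(-c3cc(OC)c(OC)cc3O)c(=O)c12.O=C=[Cr](=C=O)=C=O | intermediate (not isolated)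
14 | 6-bromo-3-(2-hydroxy-4,5-dimethoxyphenyl)-5,7,8-trimethoxy-4H-chromen-4-one | COc1c(Br)c(OC)c(OC)c2occ(-c3cc(OC)c(OC)cc3O)c(=O)c12 | intermediate
15 | 6-bromo-5,7,8-trimethoxy-3-(2,4,5-trimethoxyphenyl)-4H-chromen-4-one | COc1c(Br)c(OC)c(OC)c2occ(-c3cc(OC)c(OC)cc3OC)c(=O)c12 | intermediate
16 | 6-bromo-5-hydroxy-7,8-dimethoxy-3-(2,4,5-trimethoxyphenyl)-4H-chromen-4-one | COc1cc(OC)c(-c2coc3c(OC)c(OC)c(Br)c(O)c3c2=O)cc1OC | intermediate
17 | tributyl(3-methylbut-2-en-1-yl)stannane | CCCC[Sn](CCCC)(CCCC)CC=C(C)C | starting material
18 | 5-hydroxy-7,8-dimethoxy-6-(3-methylbut-2-en-1-yl)-3-(2,4,5-trimethoxyphenyl)-4H-chromen-4-one | COc1cc(OC)c(-c2coc3c(OC)c(OC)c(CC=C(C)C)c(O)c3c2=O)cc1OC | intermediate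
19 | 7-methoxy-6-(3-methylbut-2-en-1-yl)-3-(2,4,5-trimethoxyphenyl)-4H-chromene-4,5,8-trione | COc1cc(OC)c(-c2coc3c(c2=O)C(=O)C(CC=C(C)C)=C(OC)C3=O)cc1OC | intermediate (not isolated)
20 | 5,8-dihydroxy-7-methoxy-6-(3-methylbut-2-en-1-yl)-3-(2,4,5-trimethoxyphenyl)-4H-chromen-4-one | COc1cc(OC)c(-c2coc3c(O)c(OC)c(CC=C(C)C)c(O)c3c2=O)cc1OC | target

## Step count and least certain steps

Total: 10 steps. Longest linear sequence: 9 steps (steps 1–4 and 6–10); step 5 is a one-step side branch.

**Step 6 (key step).** The carbene complex 12 may decay thermally before the alkyne inserts. After insertion, the chromium intermediate may be diverted: the C4 carbonyl can chelate chromium, the vinylketene can close to a cyclobutenone, or a second alkyne can be taken up. Some loss of regiocontrol in the insertion is also possible. Fallback: from 4, a Suzuki–Miyaura coupling at the C3–I bond with commercial (2,4,5-trimethoxyphenyl)boronic acid (Pd(PPh3)4, zerovalent palladium, aq. Na2CO3, DME, 70 °C) should leave the hindered C6–Br bond alone and rejoin the route at 15. No new compound is made.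

**Step 9.** Oxidative addition at the doubly ortho-substituted, electron-rich bromide may be slow enough for protodebromination to take over. Allyl transposition during transfer would attach the chain through its tertiary carbon. Fallback: from 16, a Suzuki–Miyaura coupling with allylboronic acid pinacol ester (PdCl2(dppf), K3PO4, THF–H2O, 70 °C) would give 6-allyl-5-hydroxy-7,8-dimethoxy-3-(2,4,5-trimethoxyphenyl)chromen-4-one F1, whose symmetrical allyl group removes the transposition question. Cross-metathesis with 2-methylbut-2-ene (second-generation Grubbs catalyst, CH2Cl2, 40 °C) would then rejoin the route at 18.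

**Step 10.** Ligand exchange of the hydrogen-bonded 5-OH at iodine may be slow, and water may add to C2 of the electron-poor quinone before it is reduced. Fallback: from 6, the oxidation is moved to a point before ring B exists and the final step becomes a plain deprotection, rejoining the route only at 20.

- (NH4)2Ce(NO3)6 (tetravalent cerium) in MeCN–H2O would cut the para 5,8-dimethoxy pair to 6-bromo-7-methoxy-3-[(trimethylsilyl)ethynyl]chromene-4,5,8-trione F2.
- Na2S2O4 would give 6-bromo-5,8-dihydroxy-7-methoxy-3-[(trimethylsilyl)ethynyl]chromen-4-one F3.
- MOMCl and NaH in DMF would give 6-bromo-7-methoxy-5,8-bis(methoxymethoxy)-3-[(trimethylsilyl)ethynyl]chromen-4-one F4.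
- Desilylation as in step 4 would give 6-bromo-3-ethynyl-7-methoxy-5,8-bis(methoxymethoxy)chromen-4-one F5.
- Benzannulation with 12 as in step 6 would give 6-bromo-3-(2-hydroxy-4,5-dimethoxyphenyl)-7-methoxy-5,8-bis(methoxymethoxy)chromen-4-one F6.
- Methylation as in step 7 would give 6-bromo-7-methoxy-5,8-bis(methoxymethoxy)-3-(2,4,5-trimethoxyphenyl)chromen-4-one F7.
- Coupling with 17 as in step 9 would give 7-methoxy-5,8-bis(methoxymethoxy)-6-(3-methylbut-2-enyl)-3-(2,4,5-trimethoxyphenyl)chromen-4-one F8.
- Dilute HCl in MeOH at rt would then free both phenols and give 20.

**Step 4.** Fluoride or adventitious hydroxide may add to C2 and open the pyranone, and the terminal alkyne may oligomerise on concentration. Fallback: from 4, a Stille coupling with tributyl(ethynyl)stannane (Pd(PPh3)4, zerovalent palladium, toluene, 80 °C) would attach the unprotected ethynyl group directly and rejoin the route at 7, with no silyl group and no fluoride. No new compound is made.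

## Further compounds

F0 | step 6 | none | none
F1 | step 9 | 6-allyl-5-hydroxy-7,8-dimethoxy-3-(2,4,5-trimethoxyphenyl)chromen-4-one | COc1cc(OC)c(-c2coc3c(OC)c(OC)c(CC=C)c(O)c3c2=O)cc1OC
F2 | step 10 | 6-bromo-7-methoxy-3-[(trimethylsilyl)ethynyl]chromene-4,5,8-trione | COC1=C(Br)C(=O)c2c(occ(C#C[Si](C)(C)C)c2=O)C1=O
F3 | step 10 | 6-bromo-5,8-dihydroxy-7-methoxy-3-[(trimethylsilyl)ethynyl]chromen-4-one | COc1c(Br)c(O)c2c(occ(C#C[Si](C)(C)C)c2=O)c1O
F4 | step 10 | 6-bromo-7-methoxy-5,8-bis(methoxymethoxy)-3-[(trimethylsilyl)ethynyl]chromen-4-one | COCOc1c(Br)c(OC)c(OCOC)c2occ(C#C[Si](C)(C)C)c(=O)c12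
F5 | step 10 | 6-bromo-3-ethynyl-7-methoxy-5,8-bis(methoxymethoxy)chromen-4-one | COCOc1c(Br)c(OC)c(OCOC)c2occ(C#C)c(=O)c12
F6 | step 10 | 6-bromo-3-(2-hydroxy-4,5-dimethoxyphenyl)-7-methoxy-5,8-bis(methoxymethoxy)chromen-4-one | COCOc1c(Br)c(OC)c(OCOC)c2occ(-c3cc(OC)c(OC)cc3O)c(=O)c12
F7 | step 10 | 6-bromo-7-methoxy-5,8-bis(methoxymethoxy)-3-(2,4,5-trimethoxyphenyl)chromen-4-one | COCOc1c(Br)c(OC)c(OCOC)c2occ(-c3cc(OC)c(OC)cc3OC)c(=O)c12
F8 | step 10 | 7-methoxy-5,8-bis(methoxymethoxy)-6-(3-methylbut-2-enyl)-3-(2,4,5-trimethoxyphenyl)chromen-4-one | COCOc1c(CC=C(C)C)c(OC)c(OCOC)c2occ(-c3cc(OC)c(OC)cc3OC)c(=O)c12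
F0 | step 4 | none | none
A1 | alternative 1 | 4-(tert-butyldimethylsilyloxy)-7-methoxy-6-(3-methylbut-2-enyl)chromane-5,8-diol (racemic) | COc1c(O)c2OCCC(O[Si](C)(C)C(C)(C)C)c2c(O)c1CC=C(C)C
A2 | alternative 1 | 4-[4-(tert-butyldimethylsilyloxy)-3,4-dihydro-2H-pyran-6-yl]-4-hydroxy-3-methoxy-2-(3-methylbut-2-enyl)cyclobut-2-en-1-one (racemic, mixture of diastereomers) | O=C1C(CC=C(C)C)=C(OC)C1(O)C1=CC(O[Si](C)(C)C(C)(C)C)CCO1
A3 | alternative 2 | 3-[4,5-dimethoxy-2-(triisopropylsilyloxy)phenyl]-5,7-dimethoxychroman-4-one (racemic) | COc1cc(OC)c2c(c1)OCC(c1cc(OC)c(OC)cc1O[Si](C(C)C)(C(C)C)C(C)C)C2=O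
A4 | alternative 2 | 2-diazo-2-[4,5-dimethoxy-2-(triisopropylsilyloxy)phenyl]-1-(2,4,6-trimethoxyphenyl)ethanone | COc1cc(OC)c(C(=O)C(=[N+]=[N-])c2cc(OC)c(OC)cc2O[Si](C(C)C)(C(C)C)C(C)C)c(OC)c1
A5 | alternative 3 | 5-hydroxy-7-methoxy-3-(2,4,5-trimethoxyphenyl)chromen-4-one | COc1cc(O)c2c(c1)occ(-c1cc(OC)c(OC)cc1OC)c2=O
A6 | alternative 3 | 5-hydroxy-7-methoxy-2,2-dimethyl-4H-1,3-benzodioxin-4-one | COc1cc(O)c2c(c1)OC(C)(C)OC2=O
A7 | alternative 3 | 4-[(E)-2-(2,4,5-trimethoxyphenyl)ethenyl]morpholine | COc1cc(OC)c(/C=C/N2CCOCC2)cc1OC
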